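## Structural features

The target is a flavonol. Ring A (benzene) and ring C (4-pyranone) are fused through C4a–C8a, ring B is attached to C2 by the C2–C1' bond, and C3 carries the enolic hydroxyl of a 3-hydroxy-4-one unit. Ring A is a 1,2,3,5-tetraoxygenated benzene in which every position differs: free hydroxyl at C5 (peri to the C4 carbonyl), hydrogen at C6, methoxyls at C7 and C8, and the ring oxygen O1 at C8a. Ring B is 1,2,4-trioxygenated, with free hydroxyls at C2' and C4' and a methoxyl at C5'. The target has no stereocentre. The stereocentres met on the way (C2 and C4 of a chroman, in a 1,3 relation, and one cyclobutenone carbon) are transient. Fragile features are the electron-rich rings (ring A is an oxidisable hydroquinone monoether until C4 is a carbonyl), the base- and oxygen-sensitive 3-hydroxy-4-pyranone, and in the intermediates an enol ether and a benzylic C4–O bond flanked by three donor oxygens. The real difficulty is regiochemical: four hydroxyls must end free and three methylated, and on ring A the C5 oxygen must be told apart from those at C7 and C8. The key step exploits the para relation of C5–OH and C8–OMe, with C7–OMe beside C8 and hydrogen at C6. C5, C6, C7 and C8 map one to one onto the four carbons of a 3,4-dimethoxycyclobutenone, and C4a/C8a onto the enol ether double bond of a dihydropyran that already is ring C.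

## Logic of the disconnections

22 to 21: the three O–C(isopropyl) bonds at O5, O2' and O4' are cut. Isopropyl marks the oxygens that must end free and separates them from the three methoxyls. The gain is that no earlier intermediate carries a free ring B phenol. The demand is a dealkylation that removes secondary alkyl ethers and leaves methyl ethers.

21 to 19: the C3–O bond and the C2=C3 unsaturation are removed. The 3-hydroxy-4-pyranone is the tautomer of a 3,4-dione, so it can come from a saturated ketone whose only enolisable carbon is C3. Ring C simplifies to a chroman-4-one. The forward step must be a four-electron oxidation at C3 that leaves two electron-rich arenes alone.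

19 to 18 to 17: no skeletal bond is cut. The C4 carbonyl goes back to an alcohol and then to a silyl ether. A ketone at C4 would be conjugated with the enol ether used for metalation, so C4 has to travel as a protected alcohol. The demand is a non-acidic oxidation of a very easily ionised benzylic alcohol.

17 to 16: the O5–C(isopropyl) bond is cut. In 16 the phenol is a hydroquinone monoether lying ortho to an ionisable benzylic silyl ether, so it is capped before fluoride and oxidant are used. This is one added step without a separate deprotection. The demand is clean O-alkylation of a hindered phenoxide.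

16 to 13 (key disconnection): the C4a–C5 bond is cut and C5 is rejoined to C8, which restores a four-membered ring. The cut is made there because the ring A pattern is exactly that of a 4-alkenyl-3,4-dimethoxycyclobutenone with hydrogen on carbon 2. A fully differentiated benzene ring thus reduces to a cyclobutenone on an enol ether, with no arene substitution and no selective demethylation. The forward step needs the alkenyl group to rotate inward on ring opening, ring closure to outrun ketene capture, and a benzylic silyl ether that survives the heating.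

13 to 7 and 10: the C8–C8a bond (cyclobutenone quaternary carbon to pyran C6) and the O–CH3 bond of the tertiary ether are cut. This is a carbonyl addition of a vinyl anion followed by alkylation of the alkoxide, and it joins two small fragments convergently. The demands are metalation of 7 at C6 only, addition to the carbonyl of 10 that is not a vinylogous ester, and methylation in the same flask.

10 to 8: one methoxyl of the squarate is replaced by hydrogen, which becomes H6 of ring A. The gain is a commercial four-carbon unit. The demand is a single hydride transfer followed by acid-induced loss of methanol.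

7 to 6 to 5: the O–Si bond and the C4–H bond are removed, leading back to a vinylogous ester. The demands are 1,2-reduction and acid-free handling of an allylic enol ether.

5 to 2 and 3: the O1–C6 and C2–C3 bonds of the pyranone are cut (O1–C8a and C2–C3 in flavonoid numbering). The aldehyde carbon becomes C2 with ring B attached, so ring C comes from an aldehyde and a commercial diene. The demand is activation of a donor-substituted aldehyde.

2 to 1: two O–C(isopropyl) bonds are cut, leading to the commercial dihydroxy aldehyde.

## Other disconnections considered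

Alternative 1: The cut removes C1'–C2 and C2–C3 together, so that C2 comes from carbon monoxide. The methyl ketone A2, the ring B bromide A3 and CO would combine under Pd(dba)2, Xantphos and base to the 1,3-diketone A1. Oxidative addition of A3 to zerovalent palladium, CO insertion and acylation of the enolate of A2 would form both bonds in one catalytic cycle.
- In favour: the step is convergent and catalytic, and acid cyclodehydration of A1 to a chromone is reliable. On step count and convergence this plan is the better one.
- Against: A2 must already hold the full ring A pattern, so the regiochemical problem moves into the preparation of a tetraoxygenated acetophenone. The C5 oxygen arrives methylated and needs a peri-selective demethylation. A3 is an ortho-substituted, electron-rich bromide, for which oxidative addition should be slow. The free phenol of A2 can intercept the acylpalladium species by O-acylation.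
- Comparison: cyclisation of A1 leaves C3 as C–H, so both plans need a separate C3 oxygenation and are equal there. The chosen plan is longer and linear, but it fixes the ring A pattern by connectivity and its key step is a catalyst-free unimolecular reaction.

Alternative 2: The cut is C4–C4a. The acrylic acid A5, with its carboxyl cis to the aryloxy group, would be activated by trifluoroacetic anhydride as a mixed anhydride. Intramolecular Friedel–Crafts acylation at the only free ortho position of the ring A ether would close ring C to A4.
- In favour: the C3 oxygen is already in place as a benzyl ether, which is better than the chosen plan because no late oxidation at C3 is needed. The regiochemistry of acylation is unambiguous. Benzyl ethers can be removed by hydrogenolysis, which is equal to or milder than BCl3.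
- Against: A5 is a tetrasubstituted enol ether acid of defined geometry and is hard to assemble. The benzyl enol ether and both electron-rich rings must survive the acylating acid, and trifluoroacetylation could compete at the ring A carbon between two methoxyls. The C5 oxygen again arrives methylated.
- Comparison: this is a polar electrophilic substitution where the chosen plan is pericyclic. It has fewer redox changes on ring C, but it depends on arene pre-functionalisation and a selective demethylation. The step count should be similar once A5 is counted.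

Alternative 3: The cut is O1–C2, made as a ring expansion. KOH in aqueous ethanol would open the coumaranone of the aurone dibromide A7. The freed ring A phenoxide would then bond to the benzylic carbon and give the flavonol A6.
- In favour: the key step reaches the 3-hydroxy-4-pyranone oxidation level directly, which is better than the chosen plan at that point. The reagents are cheap, and the step count is expected to be equal or lower.
- Against: A7 requires bromine addition in the presence of two strongly activated rings, where ring bromination should compete. The aryl mesylates of A6 are unlikely to be inert to hot hydroxide. Ring expansions of this type are sensitive to substituents ortho to the reacting centres, and reversion to the aurone could compete. The C5 oxygen is methylated and the mesylates must still be removed.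
- Comparison: the plan is equal or better in oxidation-level economy and weaker in chemoselectivity and in differentiating the ring A oxygens.

Key step: step 7

Remarks on the chemistry:
- Every stereocentre of the intermediates is erased before the target, so racemic material is carried and each racemate is drawn as one enantiomer.
- The atom mapping of the ring expansion was checked against 13 and 16 and needs no structural correction: ketene carbon to C5, ring CH to C6, methoxy-bearing vinyl carbon to C7, methylated quaternary carbon to C8.
- Compounds 1, 3 and 8 are taken as purchasable.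

Step 1
Reactants: 1 2,4-dihydroxy-5-methoxybenzaldehyde
Product: 2 5-methoxy-2,4-di(propan-2-yloxy)benzaldehyde
Conditions: i-PrBr, K2CO3, DMF, 70 °C
Reagents that add atoms: 2-bromopropane, CC(C)Br
Why: Williamson ether synthesis on both phenoxides; heat and excess bromide are needed for the hydroxyl that is hydrogen-bonded to the aldehyde. Isopropyl ethers should resist organolithium, fluoride, oxidants and aqueous acid and can later be cleaved without loss of methyl ethers.

Step 2
Reactants: 2 5-methoxy-2,4-di(propan-2-yloxy)benzaldehyde; 3 (E)-1-methoxy-3-(trimethylsilyloxy)buta-1,3-diene (Danishefsky diene)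
Product: 5 rac-2-[5-methoxy-2,4-di(propan-2-yloxy)phenyl]-2,3-dihydro-4H-pyran-4-one, via cycloadduct 4 (not isolated)
Conditions: ZnCl2 (0.5 equiv), THF, rt; then TFA (cat.), CH2Cl2, 0 °C
Reagents that add atoms: none
Why: Lewis acid-promoted hetero-Diels–Alder cyclocondensation; ZnCl2 activates the donor-substituted carbonyl, and acid then removes the silyl group and methanol from 4 to unveil the vinylogous ester. The C2 stereocentre is formed racemic, which is acceptable because it is erased in step 11.

Step 3
Reactants: 5 rac-2-[5-methoxy-2,4-di(propan-2-yloxy)phenyl]-2,3-dihydro-4H-pyran-4-one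
Product: 6 rac-(2R,4R)-2-[5-methoxy-2,4-di(propan-2-yloxy)phenyl]-3,4-dihydro-2H-pyran-4-ol (2,4-cis)
Conditions: NaBH4, CeCl3·7H2O, MeOH, −78 → −40 °C
Reagents that add atoms: none
Why: Luche reduction; CeCl3 in methanol enforces 1,2-delivery of hydride to the vinylogous ester carbonyl. Axial attack on the half-chair with a pseudo-equatorial aryl group should give the 2,4-cis alcohol, a relation without consequence because C4 is oxidised later.

Step 4
Reactants: 6 rac-(2R,4R)-2-[5-methoxy-2,4-di(propan-2-yloxy)phenyl]-3,4-dihydro-2H-pyran-4-ol
Product: 7 rac-(2R,4R)-2-[5-methoxy-2,4-di(propan-2-yloxy)phenyl]-4-(triisopropylsilyloxy)-3,4-dihydro-2H-pyran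
Conditions: TIPSCl, imidazole, DMF, rt
Reagents that add atoms: chlorotri(propan-2-yl)silane, CC(C)[Si](Cl)(C(C)C)C(C)C
Why: Silylation of a secondary allylic alcohol under basic conditions that avoid Ferrier-type ionisation of the enol ether. The triisopropylsilyl group has no Si–CH3 to be metalated and shields the C4 oxygen from t-BuLi in step 6.

Step 5
Reactants: 8 dimethyl squarate (3,4-dimethoxycyclobut-3-ene-1,2-dione)
Product: 10 3-methoxycyclobut-3-ene-1,2-dione, via hydroxycyclobutenone 9 (not isolated)
Conditions: LiAlH(O-t-Bu)3, THF, −78 → −20 °C; then 6 M HCl, CH2Cl2, 0 °C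
Reagents that add atoms: none
Why: The hindered hydride reduces one squarate carbonyl once; acid then ionises the allylic alcohol 9, and hydrolysis of the methoxy-stabilised cation with loss of methanol gives the semisquarate, a known route to cyclobutenediones with hydrogen on the ring. That hydrogen becomes H6 of ring A.

Step 6
Reactants: 7 rac-(2R,4R)-2-[5-methoxy-2,4-di(propan-2-yloxy)phenyl]-4-(triisopropylsilyloxy)-3,4-dihydro-2H-pyran; 10 3-methoxycyclobut-3-ene-1,2-dione
Product: 13 rac-4-{(2R,4R)-2-[5-methoxy-2,4-di(propan-2-yloxy)phenyl]-4-(triisopropylsilyloxy)-3,4-dihydro-2H-pyran-6-yl}-3,4-dimethoxycyclobut-2-en-1-one (both configurations at the cyclobutenone carbon), via lithiodihydropyran 11 (not isolated), via lithium alkoxide 12 (not isolated)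
Conditions: t-BuLi, THF, −78 → 0 °C; then 10, −78 °C; then MeOTf, −78 → −20 °C
Reagents that add atoms: methyl trifluoromethanesulfonate, COS(=O)(=O)C(F)(F)F
Why: Kinetic α-lithiation of the cyclic enol ether at C6 (as in glycal lithiation), 1,2-addition to the carbonyl of 10 that is not deactivated as a vinylogous ester, and O-methylation of the lithium alkoxide in the same flask. The new quaternary stereocentre is uncontrolled and is destroyed in step 7; methylation at this stage is what later makes O8 a methyl ether and leaves O5 free.

Step 7
Reactants: 13 rac-4-{(2R,4R)-2-[5-methoxy-2,4-di(propan-2-yloxy)phenyl]-4-(triisopropylsilyloxy)-3,4-dihydro-2H-pyran-6-yl}-3,4-dimethoxycyclobut-2-en-1-one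
Product: 16 rac-(2R,4R)-7,8-dimethoxy-2-[5-methoxy-2,4-di(propan-2-yloxy)phenyl]-4-(triisopropylsilyloxy)-3,4-dihydro-2H-chromen-5-ol, via dienylketene 14 (not isolated), via cyclohexadienone 15 (not isolated)
Conditions: toluene (0.02 M, degassed), 105 °C, Ar, base-washed glassware
Reagents that add atoms: none
Why: Thermal conrotatory four-electron electrocyclic opening of the cyclobutenone (cleavage of its C1–C4 bond) gives the dienylketene 14; the closest known reaction type is the Moore ring expansion of 4-alkenyl-4-alkoxycyclobutenones, which is known for adducts of lithiated dihydropyrans. The torquoselectivity is set by the methoxyl on the quaternary carbon, which as a donor rotates outward and so turns the dihydropyranyl group inward, cis to the ketene. Six-electron disrotatory electrocyclisation then joins the electrophilic ketene carbon to C5 of the dihydropyran, the nucleophilic β-carbon of the enol ether, forming C4a–C5 and closing ring A as a six-membered carbocycle (15) in a pericyclic mode, not a polar exo or endo closure. Enolisation of 15 to the phenol 16 makes the sequence irreversible through aromatisation. No new stereocentre is formed: the cyclobutenone stereocentre disappears, so both diastereomers of 13 converge, and C2 and C4 are untouched. The regiochemistry follows from connectivity alone: ketene carbon to C5 (free hydroxyl), ring CH to C6, methoxy-bearing vinyl carbon to C7, methylated quaternary carbon to C8. The step needs ring closure to win over intermolecular ketene capture and over ionisation of the C4 silyl ether beside the new phenol; high dilution in a degassed aprotic solvent and the lowest effective temperature should secure this.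

Step 8
Reactants: 16 rac-(2R,4R)-7,8-dimethoxy-2-[5-methoxy-2,4-di(propan-2-yloxy)phenyl]-4-(triisopropylsilyloxy)-3,4-dihydro-2H-chromen-5-ol
Product: 17 rac-(2R,4R)-7,8-dimethoxy-2-[5-methoxy-2,4-di(propan-2-yloxy)phenyl]-5-(propan-2-yloxy)-4-(triisopropylsilyloxy)-3,4-dihydro-2H-chromene
Conditions: i-PrBr, Cs2CO3, DMF (degassed), 50 °C
Reagents that add atoms: 2-bromopropane, CC(C)Br
Why: Williamson etherification of the only phenol; it masks the hydroquinone-monoether character of ring A and removes the ortho-hydroxybenzyl relation to the C4 silyl ether before fluoride and oxidant are used. The extra ether costs no later step because it is cleaved together with the ring B ethers in step 12.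

Step 9
Reactants: 17 rac-(2R,4R)-7,8-dimethoxy-2-[5-methoxy-2,4-di(propan-2-yloxy)phenyl]-5-(propan-2-yloxy)-4-(triisopropylsilyloxy)-3,4-dihydro-2H-chromene
Product: 18 rac-(2R,4R)-7,8-dimethoxy-2-[5-methoxy-2,4-di(propan-2-yloxy)phenyl]-5-(propan-2-yloxy)-3,4-dihydro-2H-chromen-4-ol
Conditions: n-Bu4NF, THF, rt
Reagents that add atoms: none
Why: Fluoride cleavage of the secondary silyl ether under basic, non-ionising conditions; the aryl alkyl ethers are inert.

Step 10
Reactants: 18 rac-(2R,4R)-7,8-dimethoxy-2-[5-methoxy-2,4-di(propan-2-yloxy)phenyl]-5-(propan-2-yloxy)-3,4-dihydro-2H-chromen-4-ol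
Product: 19 rac-7,8-dimethoxy-2-[5-methoxy-2,4-di(propan-2-yloxy)phenyl]-5-(propan-2-yloxy)-2,3-dihydro-4H-chromen-4-one
Conditions: Dess–Martin periodinane, NaHCO3, CH2Cl2, 0 °C → rt
Reagents that add atoms: none
Why: Dess–Martin oxidation of a secondary benzylic alcohol; the NaHCO3 buffer removes acetic acid, which could ionise the benzylic C4–O bond flanked by three donor oxygens. C4 becomes the flavanone carbonyl and only the C2 stereocentre remains.

Step 11
Reactants: 19 rac-7,8-dimethoxy-2-[5-methoxy-2,4-di(propan-2-yloxy)phenyl]-5-(propan-2-yloxy)-2,3-dihydro-4H-chromen-4-one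
Product: 21 3-hydroxy-7,8-dimethoxy-2-[5-methoxy-2,4-di(propan-2-yloxy)phenyl]-5-(propan-2-yloxy)-4H-chromen-4-one, via oxime 20 (not isolated)
Conditions: isopentyl nitrite, conc. HCl, EtOH–THF, 0 °C → rt; then 10% aq. H2SO4, AcOH, 80 °C
Reagents that add atoms: water, O
Why: Acid-catalysed α-nitrosation of the ketone at its only enolisable carbon (the classical isonitroso route from flavanones to flavonols) gives the α-oximino ketone 20. Hydrolysis of the oxime gives the 3,4-dione, which tautomerises to the aromatic 3-hydroxy-4-pyranone and erases C2; any 5-O-dealkylated material formed in the hot acid would converge on 22 in step 12.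

Step 12
Reactants: 21 3-hydroxy-7,8-dimethoxy-2-[5-methoxy-2,4-di(propan-2-yloxy)phenyl]-5-(propan-2-yloxy)-4H-chromen-4-one
Product: 22 2-(2,4-dihydroxy-5-methoxyphenyl)-3,5-dihydroxy-7,8-dimethoxy-4H-chromen-4-one (CNP0319239.0)
Conditions: BCl3, CH2Cl2, −78 → 0 °C; then H2O
Reagents that add atoms: none
Why: BCl3 cleaves isopropyl aryl ethers much faster than methyl aryl ethers that are not next to a carbonyl; the 5-isopropoxy group is further activated by chelation of boron between O5 and the C4 carbonyl. All three isopropyl groups leave as 2-chloropropane and the target results.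

Compound list

1 | 2,4-dihydroxy-5-methoxybenzaldehyde | COc1cc(C=O)c(O)cc1O | starting material
2 | 5-methoxy-2,4-di(propan-2-yloxy)benzaldehyde | COc1cc(C=O)c(OC(C)C)cc1OC(C)C | intermediate
3 | (E)-1-methoxy-3-(trimethylsilyloxy)buta-1,3-diene | CO/C=C/C(=C)O[Si](C)(C)C | starting material
4 | 6-methoxy-2-[5-methoxy-2,4-di(propan-2-yloxy)phenyl]-4-(trimethylsilyloxy)-3,6-dihydro-2H-pyran (racemic, both C6 epimers; not isolated) | COC1C=C(O[Si](C)(C)C)CC(c2cc(OC)c(OC(C)C)cc2OC(C)C)O1 | intermediate
5 | rac-2-[5-methoxy-2,4-di(propan-2-yloxy)phenyl]-2,3-dihydro-4H-pyran-4-one | O=C1C=COC(c2cc(OC)c(OC(C)C)cc2OC(C)C)C1 | intermediate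
6 | rac-(2R,4R)-2-[5-methoxy-2,4-di(propan-2-yloxy)phenyl]-3,4-dihydro-2H-pyran-4-ol (cis) | O[C@H]1C=CO[C@@H](c2cc(OC)c(OC(C)C)cc2OC(C)C)C1 | intermediate
7 | rac-(2R,4R)-2-[5-methoxy-2,4-di(propan-2-yloxy)phenyl]-4-(triisopropylsilyloxy)-3,4-dihydro-2H-pyran | CC(C)[Si](C(C)C)(C(C)C)O[C@H]1C=CO[C@@H](c2cc(OC)c(OC(C)C)cc2OC(C)C)C1 | intermediate
8 | dimethyl squarate | COC1=C(OC)C(=O)C1=O | starting material
9 | rac-4-hydroxy-2,3-dimethoxycyclobut-2-en-1-one (not isolated) | COC1=C(OC)C(O)C1=O | intermediate
10 | 3-methoxycyclobut-3-ene-1,2-dione | COC1=CC(=O)C1=O | intermediate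
11 | rac-{(2R,4R)-2-[5-methoxy-2,4-di(propan-2-yloxy)phenyl]-4-(triisopropylsilyloxy)-3,4-dihydro-2H-pyran-6-yl}lithium (not isolated) | [Li]C1=C[C@H](O[Si](C(C)C)(C(C)C)C(C)C)C[C@H](c2cc(OC)c(OC(C)C)cc2OC(C)C)O1 | intermediate
12 | lithium alkoxide of the 4-hydroxy-3-methoxycyclobutenone adduct of 11 and 10 (racemic, both configurations at the carbinol carbon; not isolated) | COC1=CC(=O)C1(O[Li])C1=C[C@H](O[Si](C(C)C)(C(C)C)C(C)C)C[C@H](c2cc(OC)c(OC(C)C)cc2OC(C)C)O1 | intermediate
13 | rac-4-{(2R,4R)-2-[5-methoxy-2,4-di(propan-2-yloxy)phenyl]-4-(triisopropylsilyloxy)-3,4-dihydro-2H-pyran-6-yl}-3,4-dimethoxycyclobut-2-en-1-one (both configurations at the cyclobutenone carbon) | COC1=CC(=O)C1(OC)C1=C[C@H](O[Si](C(C)C)(C(C)C)C(C)C)C[C@H](c2cc(OC)c(OC(C)C)cc2OC(C)C)O1 | intermediate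
14 | rac-(3Z)-3,4-dimethoxy-4-{(2R,4R)-2-[5-methoxy-2,4-di(propan-2-yloxy)phenyl]-4-(triisopropylsilyloxy)-3,4-dihydro-2H-pyran-6-yl}buta-1,3-dien-1-one (not isolated) | O=C=C/C(OC)=C(OC)\C1=C[C@H](O[Si](C(C)C)(C(C)C)C(C)C)C[C@H](c2cc(OC)c(OC(C)C)cc2OC(C)C)O1 | intermediate
15 | rac-(2R,4R)-7,8-dimethoxy-2-[5-methoxy-2,4-di(propan-2-yloxy)phenyl]-4-(triisopropylsilyloxy)-2,3,4,4a-tetrahydro-5H-chromen-5-one (C4a unassigned; not isolated) | O=C1C=C(OC)C(OC)=C2O[C@@H](c3cc(OC)c(OC(C)C)cc3OC(C)C)C[C@@H](O[Si](C(C)C)(C(C)C)C(C)C)C12 | intermediate
16 | rac-(2R,4R)-7,8-dimethoxy-2-[5-methoxy-2,4-di(propan-2-yloxy)phenyl]-4-(triisopropylsilyloxy)-3,4-dihydro-2H-chromen-5-ol | COc1cc(O)c2c(c1OC)O[C@@H](c1cc(OC)c(OC(C)C)cc1OC(C)C)C[C@H]2O[Si](C(C)C)(C(C)C)C(C)C | intermediate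
17 | rac-(2R,4R)-7,8-dimethoxy-2-[5-methoxy-2,4-di(propan-2-yloxy)phenyl]-5-(propan-2-yloxy)-4-(triisopropylsilyloxy)-3,4-dihydro-2H-chromene | COc1cc(OC(C)C)c2c(c1OC)O[C@@H](c1cc(OC)c(OC(C)C)cc1OC(C)C)C[C@H]2O[Si](C(C)C)(C(C)C)C(C)C | intermediate
18 | rac-(2R,4R)-7,8-dimethoxy-2-[5-methoxy-2,4-di(propan-2-yloxy)phenyl]-5-(propan-2-yloxy)-3,4-dihydro-2H-chromen-4-ol | COc1cc(OC(C)C)c2c(c1OC)O[C@@H](c1cc(OC)c(OC(C)C)cc1OC(C)C)C[C@H]2O | intermediate
19 | rac-7,8-dimethoxy-2-[5-methoxy-2,4-di(propan-2-yloxy)phenyl]-5-(propan-2-yloxy)-2,3-dihydro-4H-chromen-4-one | COc1cc(OC(C)C)c2c(c1OC)OC(c1cc(OC)c(OC(C)C)cc1OC(C)C)CC2=O | intermediate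
20 | rac-3-(hydroxyimino)-7,8-dimethoxy-2-[5-methoxy-2,4-di(propan-2-yloxy)phenyl]-5-(propan-2-yloxy)-2,3-dihydro-4H-chromen-4-one (oxime geometry unassigned; not isolated) | COc1cc(OC(C)C)c2c(c1OC)OC(c1cc(OC)c(OC(C)C)cc1OC(C)C)C(=NO)C2=O | intermediate
21 | 3-hydroxy-7,8-dimethoxy-2-[5-methoxy-2,4-di(propan-2-yloxy)phenyl]-5-(propan-2-yloxy)-4H-chromen-4-one | COc1cc(OC(C)C)c2c(=O)c(O)c(-c3cc(OC)c(OC(C)C)cc3OC(C)C)oc2c1OC | intermediate
22 | 2-(2,4-dihydroxy-5-methoxyphenyl)-3,5-dihydroxy-7,8-dimethoxy-4H-chromen-4-one | COc1cc(-c2oc3c(OC)c(OC)cc(O)c3c(=O)c2O)c(O)cc1O | target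

Total step count: 12. Longest linear sequence: 11 steps (steps 1–4 and 6–12, from 1 to 22); step 5 is a one-step side branch from 8.

Least certain steps

Step 7 (key step). The most likely failure is ionisation of the C4 silyloxy group, assisted by the phenol that has just formed ortho to it, with loss of silanol. The hot, electron-rich hydroquinone monoether may also be oxidised by air. The benzylic carbon is flanked by three donor oxygens, so the barrier to this loss is low. The fallback sets out from 13 and returns at 17. The ring expansion would be run in toluene containing N,O-bis(trimethylsilyl)acetamide, so that the phenol is silylated as it forms and never accumulates. This would give rac-(2R,4R)-7,8-dimethoxy-2-[5-methoxy-2,4-di(propan-2-yloxy)phenyl]-4-(triisopropylsilyloxy)-5-(trimethylsilyloxy)-3,4-dihydro-2H-chromene F1. Treating F1 with CsF and 2-bromopropane in DMF (fluoride-mediated desilylative alkylation of an aryl silyl ether) should then give 17 directly.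

Step 6. Deprotonation may compete at other sites: between the two isopropoxy groups of ring B (ortho-lithiation) or at the benzylic C2–H. Residual base may also attack 10. These risks arise because t-BuLi is unselective once the enol ether C–H is not clearly the most accessible. The fallback sets out from 7 and returns at 13, and replaces the kinetic vinyl deprotonation by an anomeric sulfone anion.
- Acid-catalysed addition of thiophenol to the enol ether (PhSH, PPh3·HBr cat., CH2Cl2) would give the thioacetal triisopropyl{[2-[5-methoxy-2,4-di(propan-2-yloxy)phenyl]-6-(phenylsulfanyl)oxan-4-yl]oxy}silane F2.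
- Oxidation with mCPBA would give the sulfone 2-[5-methoxy-2,4-di(propan-2-yloxy)phenyl]-6-(phenylsulfonyl)-4-(triisopropylsilyloxy)oxane F3.
- n-BuLi at −78 °C should deprotonate only the carbon between sulfone and ring oxygen. Addition to 10 and methylation with MeOTf would give the sulfonyl adduct 3,4-dimethoxy-4-[6-[5-methoxy-2,4-di(propan-2-yloxy)phenyl]-2-(phenylsulfonyl)-4-(triisopropylsilyloxy)oxan-2-yl]cyclobut-2-en-1-one F4.
- F4 should lose benzenesulfinic acid on warming with Et3N, a known way from anomeric sulfones to 6-substituted dihydropyrans, and give 13.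

Step 11. Nitrosation or oxidation may occur on the aromatic rings (C6 of ring A, C3' of ring B) in place of C3, and the oxime may hydrolyse incompletely. Both rings carry three or four donor oxygens. The fallback sets out from 19 and returns at 21.
- Soft enolisation with TMSOTf and Et3N would give the silyl enol ether rac-{[7,8-dimethoxy-2-[5-methoxy-2,4-di(propan-2-yloxy)phenyl]-5-(propan-2-yloxy)-2H-chromen-4-yl]oxy}trimethylsilane F5.
- Rubottom oxidation with dimethyldioxirane and mild acidic work-up would give the alcohol rac-(2R,3R)-3-hydroxy-7,8-dimethoxy-2-[5-methoxy-2,4-di(propan-2-yloxy)phenyl]-5-(propan-2-yloxy)-2,3-dihydro-4H-chromen-4-one F6 (trans, oxidant anti to the aryl group).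
- Parikh–Doering oxidation of F6 (SO3·pyridine, DMSO, Et3N) would give the 3,4-dione, which tautomerises to 21.

Step 2. The cycloaddition may be slow because the aldehyde is strongly deactivated by its ortho and para alkoxy groups. The Lewis acid may also ionise the benzylic C2–O bond of the product. The fallback sets out from 2 and returns at 5. Aldol addition of the lithium enolate of (E)-4-methoxybut-3-en-2-one (LiN(i-Pr)2, THF, −78 °C) to 2 would give the aldol adduct rac-(1E)-5-hydroxy-1-methoxy-5-[5-methoxy-2,4-di(propan-2-yloxy)phenyl]pent-1-en-3-one F7. Acid-catalysed cyclisation of F7 with loss of methanol (TFA cat., CH2Cl2) would give 5.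

Further compounds

F1 | step 7 | rac-(2R,4R)-7,8-dimethoxy-2-[5-methoxy-2,4-di(propan-2-yloxy)phenyl]-4-(triisopropylsilyloxy)-5-(trimethylsilyloxy)-3,4-dihydro-2H-chromene | COc1cc(O[Si](C)(C)C)c2c(c1OC)O[C@@H](c1cc(OC)c(OC(C)C)cc1OC(C)C)C[C@H]2O[Si](C(C)C)(C(C)C)C(C)C
F2 | step 6 | triisopropyl{[2-[5-methoxy-2,4-di(propan-2-yloxy)phenyl]-6-(phenylsulfanyl)oxan-4-yl]oxy}silane (racemic, aryl and silyloxy cis, both configurations at the sulfur-bearing carbon) | CC(C)[Si](C(C)C)(C(C)C)O[C@H]1CC(Sc2ccccc2)O[C@@H](c2cc(OC)c(OC(C)C)cc2OC(C)C)C1
F3 | step 6 | 2-[5-methoxy-2,4-di(propan-2-yloxy)phenyl]-6-(phenylsulfonyl)-4-(triisopropylsilyloxy)oxane (racemic, aryl and silyloxy cis, both configurations at the sulfonyl-bearing carbon) | CC(C)[Si](C(C)C)(C(C)C)O[C@H]1CC(S(=O)(=O)c2ccccc2)O[C@@H](c2cc(OC)c(OC(C)C)cc2OC(C)C)C1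
F4 | step 6 | 3,4-dimethoxy-4-[6-[5-methoxy-2,4-di(propan-2-yloxy)phenyl]-2-(phenylsulfonyl)-4-(triisopropylsilyloxy)oxan-2-yl]cyclobut-2-en-1-one (racemic, aryl and silyloxy cis, other centres as mixture) | COC1=CC(=O)C1(OC)C1(S(=O)(=O)c2ccccc2)C[C@H](O[Si](C(C)C)(C(C)C)C(C)C)C[C@H](c2cc(OC)c(OC(C)C)cc2OC(C)C)O1
F5 | step 11 | rac-{[7,8-dimethoxy-2-[5-methoxy-2,4-di(propan-2-yloxy)phenyl]-5-(propan-2-yloxy)-2H-chromen-4-yl]oxy}trimethylsilane | COc1cc(OC(C)C)c2c(c1OC)OC(c1cc(OC)c(OC(C)C)cc1OC(C)C)C=C2O[Si](C)(C)C
F6 | step 11 | rac-(2R,3R)-3-hydroxy-7,8-dimethoxy-2-[5-methoxy-2,4-di(propan-2-yloxy)phenyl]-5-(propan-2-yloxy)-2,3-dihydro-4H-chromen-4-one (trans) | COc1cc(OC(C)C)c2c(c1OC)O[C@H](c1cc(OC)c(OC(C)C)cc1OC(C)C)[C@@H](O)C2=O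
F7 | step 2 | rac-(1E)-5-hydroxy-1-methoxy-5-[5-methoxy-2,4-di(propan-2-yloxy)phenyl]pent-1-en-3-one | CO/C=C/C(=O)CC(O)c1cc(OC)c(OC(C)C)cc1OC(C)C
A1 | alternative 1 | 1-[2,4-bis(benzyloxy)-5-methoxyphenyl]-3-(2-hydroxy-3,4,6-trimethoxyphenyl)propane-1,3-dione | O=C(CC(=O)c1cc(OC)c(OCc2ccccc2)cc1OCc1ccccc1)c1c(OC)cc(OC)c(OC)c1O
A2 | alternative 1 | 1-(2-hydroxy-3,4,6-trimethoxyphenyl)ethan-1-one | CC(=O)c1c(OC)cc(OC)c(OC)c1O
A3 | alternative 1 | 1-bromo-2,4-bis(benzyloxy)-5-methoxybenzene | COc1cc(Br)c(OCc2ccccc2)cc1OCc1ccccc1
A4 | alternative 2 | 3-(benzyloxy)-2-[2,4-bis(benzyloxy)-5-methoxyphenyl]-5,7,8-trimethoxy-4H-chromen-4-one | O=c1c(OCc2ccccc2)c(-c2cc(OC)c(OCc3ccccc3)cc2OCc2ccccc2)oc2c(OC)c(OC)cc(OC)c12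
A5 | alternative 2 | (2E)-2-(benzyloxy)-3-[2,4-bis(benzyloxy)-5-methoxyphenyl]-3-(2,3,5-trimethoxyphenoxy)prop-2-enoic acid | OC(=O)/C(OCc1ccccc1)=C(\Oc1cc(OC)cc(OC)c1OC)c1cc(OC)c(OCc2ccccc2)cc1OCc1ccccc1
A6 | alternative 3 | 3-hydroxy-5,7,8-trimethoxy-2-[5-methoxy-2,4-bis(methylsulfonyloxy)phenyl]-4H-chromen-4-one | O=c1c(O)c(-c2cc(OC)c(OS(C)(=O)=O)cc2OS(C)(=O)=O)oc2c(OC)c(OC)cc(OC)c12
A7 | alternative 3 | 2-bromo-2-{bromo[5-methoxy-2,4-bis(methylsulfonyloxy)phenyl]methyl}-4,6,7-trimethoxy-1-benzofuran-3(2H)-one (mixture of stereoisomers) | COc1cc(OC)c2c(c1OC)OC(Br)(C(Br)c1cc(OC)c(OS(C)(=O)=O)cc1OS(C)(=O)=O)C2=O
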